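**Assumption:** CNP0152559.1 is taken exactly as the given SMILES, i.e. (3aR,4R,5Z,7S,9S,10Z,11aS)-7,9-dihydroxy-6,10-dimethyl-3-methylidene-2-oxo-2,3,3a,4,7,8,9,11a-octahydrocyclodeca[b]furan-4-yl (2Z)-2-methylbut-2-enoate (an angelate); these locants are used below.

## Retrosynthetic overview

1. Last C–C bond: the ten-membered ring is closed at C9–C10 by an intramolecular Nozaki–Hiyama–Kishi reaction; C9 is then set by oxidation and hydroxyl-directed 1,3-anti reduction.
2. Late fragment coupling at C3a–C4: chromium-mediated allylation of a C7 (Z)-enal (fragment B) with a C8 bromomethyl butenolide (fragment A) creates the α-methylene lactone and sets C3a and C4; the angelate is put on the new C4 hydroxyl straight afterwards.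
3. Fragment A: kinetic resolution (C11a), directed trans-hydroalumination/iodination ((Z)-iodoalkene, C10=C11), ester formation and ring-closing metathesis.
4. Fragment B: propiolate addition, Midland reduction (C7), syn-carbocupration ((Z)-C5=C6).
5. Ring order: butenolide (step 7), then α-methylene-γ-butyrolactone by allylic transposition (step 19), then the ten-membered carbocycle (step 22).

## Fragment A (bromolactone)

Step 1
Reactants: 1 acrolein; 2 prop-1-ynylmagnesium bromide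
Product: 3 hex-1-en-4-yn-3-ol (racemic)
Conditions: THF, −78 → 0 °C; aqueous work-up
Reagents that add atoms: none
Why: Grignard 1,2-addition of the alkynyl reagent to the enal carbonyl gives the racemic vinyl propynyl carbinol.

Step 2
Reactants: 3 hex-1-en-4-yn-3-ol (racemic)
Product: 4 (3R)-hex-1-en-4-yn-3-ol
Conditions: Ti(OiPr)4 (10 mol%), D-(−)-diisopropyl tartrate (15 mol%), t-BuOOH (0.6 equiv), 4 Å MS, CH2Cl2, −20 °C, to ca. 55% conversion
Reagents that add atoms: none
Why: Sharpless kinetic resolution, in which the D-(−)-tartrate catalyst epoxidises the vinyl group of the (S)-alcohol much faster, so the (R)-alcohol (future C11a) is recovered in high ee while the alkyne is inert.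

Step 3
Reactants: 4 (3R)-hex-1-en-4-yn-3-ol
Product: 6 (3R,4Z)-5-iodohexa-1,4-dien-3-ol, via cyclic alkenylalanate 5 (not isolated)
Conditions: NaAlH2(OCH2CH2OMe)2 (Red-Al), THF, 0 °C → rt; then I2, THF, −78 °C
Reagents that add atoms: iodine, II
Why: Hydroxyl-directed trans-hydroalumination puts aluminium on the distal alkyne carbon cis to the carbinol, and iododealumination with retention gives the (Z)-iodoalkene that fixes the C10=C11 geometry.

Step 4
Reactants: 7 methyl 2-(hydroxymethyl)prop-2-enoate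
Product: 8 methyl 2-({[tert-butyl(dimethyl)silyl]oxy}methyl)prop-2-enoate
Conditions: TBSCl, imidazole, CH2Cl2, 0 °C → rt
Reagents that add atoms: tert-butyldimethylsilyl chloride, CC(C)(C)[Si](C)(C)Cl
Why: Silyl ether formation protects the primary allylic hydroxyl.

Step 5
Reactants: 8 methyl 2-({[tert-butyl(dimethyl)silyl]oxy}methyl)prop-2-enoate
Product: 9 2-({[tert-butyl(dimethyl)silyl]oxy}methyl)prop-2-enoic acid
Conditions: LiOH, THF/H2O, 0 °C; then 1 M HCl to pH 4
Reagents that add atoms: lithium hydroxide, [Li+].[OH-]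
Why: Ester saponification under cold conditions that leave the primary TBS ether in place.

Step 6
Reactants: 6 (3R,4Z)-5-iodohexa-1,4-dien-3-ol; 9 2-({[tert-butyl(dimethyl)silyl]oxy}methyl)prop-2-enoic acid
Product: 10 (3R,4Z)-5-iodohexa-1,4-dien-3-yl 2-({[tert-butyl(dimethyl)silyl]oxy}methyl)prop-2-enoate
Conditions: DCC, DMAP (10 mol%), CH2Cl2, 0 °C → rt
Reagents that add atoms: none
Why: Steglich esterification acylates the bis-allylic alcohol on oxygen, so the carbinol centre is retained.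

Step 7
Reactants: 10 (3R,4Z)-5-iodohexa-1,4-dien-3-yl 2-({[tert-butyl(dimethyl)silyl]oxy}methyl)prop-2-enoate
Product: 11 (5R)-3-({[tert-butyl(dimethyl)silyl]oxy}methyl)-5-[(1Z)-2-iodoprop-1-en-1-yl]furan-2(5H)-one
Conditions: second-generation Hoveyda–Grubbs catalyst RuCl2(H2IMes)(=CH-C6H4-2-OiPr) (5 mol%), toluene (0.01 M), 80 °C
Reagents that add atoms: none
Why: Ring-closing metathesis between the vinyl group and the 1,1-disubstituted acrylate closes the butenolide with loss of ethene, while the trisubstituted iodoalkene is too hindered to take part.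

Step 8
Reactants: 11 (5R)-3-({[tert-butyl(dimethyl)silyl]oxy}methyl)-5-[(1Z)-2-iodoprop-1-en-1-yl]furan-2(5H)-one
Product: 12 (5R)-3-(hydroxymethyl)-5-[(1Z)-2-iodoprop-1-en-1-yl]furan-2(5H)-one
Conditions: HF·pyridine, THF, 0 °C
Reagents that add atoms: none
Why: Acidic desilylation frees the primary alcohol without exposing the base-sensitive C5–H of the butenolide to a basic fluoride source.

Step 9
Reactants: 12 (5R)-3-(hydroxymethyl)-5-[(1Z)-2-iodoprop-1-en-1-yl]furan-2(5H)-one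
Product: 13 (5R)-3-(bromomethyl)-5-[(1Z)-2-iodoprop-1-en-1-yl]furan-2(5H)-one
Conditions: CBr4, PPh3, CH2Cl2, 0 °C
Reagents that add atoms: carbon tetrabromide, BrC(Br)(Br)Br
Why: Appel reaction turns the primary allylic alcohol into the bromide under neutral conditions that do not epimerise C5.

## Fragment B ((Z)-enal)

Step 10
Reactants: 14 propane-1,3-diol
Product: 15 3-[(triethylsilyl)oxy]propan-1-ol
Conditions: NaH (1.0 equiv), THF, 0 °C; then Et3SiCl (1.0 equiv), rt
Reagents that add atoms: chlorotriethylsilane, CC[Si](CC)(CC)Cl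
Why: Monosilylation of the symmetrical diol through its sparingly soluble monosodium alkoxide.

Step 11
Reactants: 15 3-[(triethylsilyl)oxy]propan-1-ol
Product: 16 3-[(triethylsilyl)oxy]propanal
Conditions: Dess–Martin periodinane, NaHCO3, CH2Cl2, 0 °C → rt
Reagents that add atoms: none
Why: Dess–Martin oxidation stops at the aldehyde and leaves the primary triethylsilyl ether intact.

Step 12
Reactants: 16 3-[(triethylsilyl)oxy]propanal; 17 methyl prop-2-ynoate
Product: 19 methyl 4-hydroxy-6-[(triethylsilyl)oxy]hex-2-ynoate (racemic), via lithium acetylide 18 (not isolated)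
Conditions: LiN(SiMe3)2, THF, −78 °C; then 16, −78 °C
Reagents that add atoms: none
Why: Carbonyl alkynylation by the lithiated propiolate gives the γ-hydroxy ynoate.

Step 13
Reactants: 19 methyl 4-hydroxy-6-[(triethylsilyl)oxy]hex-2-ynoate (racemic)
Product: 20 methyl 4-oxo-6-[(triethylsilyl)oxy]hex-2-ynoate
Conditions: Dess–Martin periodinane, NaHCO3, CH2Cl2, 0 °C
Reagents that add atoms: none
Why: Dess–Martin oxidation of the propargylic alcohol gives the ynone needed for a reagent-controlled reduction.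

Step 14
Reactants: 20 methyl 4-oxo-6-[(triethylsilyl)oxy]hex-2-ynoate
Product: 21 methyl (4S)-4-hydroxy-6-[(triethylsilyl)oxy]hex-2-ynoate
Conditions: (S)-Alpine-Borane [B-isopinocampheyl-9-BBN from (−)-α-pinene], THF, rt; then CH3CHO; then HOCH2CH2NH2
Reagents that add atoms: none
Why: Midland reduction, in which the alkyne is the small group in the boat-like transition state, so the borane from (−)-α-pinene gives the (S)-propargylic alcohol (future C7).

Step 15
Reactants: 21 methyl (4S)-4-hydroxy-6-[(triethylsilyl)oxy]hex-2-ynoate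
Product: 22 methyl (4S)-4-{[tert-butyl(dimethyl)silyl]oxy}-6-[(triethylsilyl)oxy]hex-2-ynoate
Conditions: TBSCl, imidazole, DMF, rt
Reagents that add atoms: tert-butyldimethylsilyl chloride, CC(C)(C)[Si](C)(C)Cl
Why: Silylation protects the secondary hydroxyl so that it cannot lactonise after the cuprate step.

Step 16
Reactants: 22 methyl (4S)-4-{[tert-butyl(dimethyl)silyl]oxy}-6-[(triethylsilyl)oxy]hex-2-ynoate
Product: 23 methyl (2Z,4S)-4-{[tert-butyl(dimethyl)silyl]oxy}-3-methyl-6-[(triethylsilyl)oxy]hex-2-enoate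
Conditions: Me2CuLi (from CuI and 2 MeLi), THF, −78 °C; MeOH quench at −78 °C
Reagents that add atoms: lithium dimethylcuprate, [Li+].C[Cu-]C
Why: Syn carbocupration of the ynoate followed by cold protonation places methyl and hydrogen cis, so the silyloxy carbon ends up cis to the ester, which is the (Z)-C5=C6 alkene of the target.

Step 17
Reactants: 23 methyl (2Z,4S)-4-{[tert-butyl(dimethyl)silyl]oxy}-3-methyl-6-[(triethylsilyl)oxy]hex-2-enoate
Product: 24 (2Z,4S)-4-{[tert-butyl(dimethyl)silyl]oxy}-3-methyl-6-[(triethylsilyl)oxy]hex-2-en-1-ol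
Conditions: i-Bu2AlH (2.2 equiv), CH2Cl2, −78 °C
Reagents that add atoms: none
Why: Hydride reduction of the enoate to the allylic alcohol at low temperature leaves the alkene geometry untouched.

Step 18
Reactants: 24 (2Z,4S)-4-{[tert-butyl(dimethyl)silyl]oxy}-3-methyl-6-[(triethylsilyl)oxy]hex-2-en-1-ol
Product: 25 (2Z,4S)-4-{[tert-butyl(dimethyl)silyl]oxy}-3-methyl-6-[(triethylsilyl)oxy]hex-2-enal
Conditions: MnO2, CH2Cl2, rt
Reagents that add atoms: none
Why: Allylic oxidation with MnO2 under neutral conditions gives the (Z)-enal without Z/E isomerisation.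

## Coupling and endgame

Step 19
Reactants: 13 (5R)-3-(bromomethyl)-5-[(1Z)-2-iodoprop-1-en-1-yl]furan-2(5H)-one; 25 (2Z,4S)-4-{[tert-butyl(dimethyl)silyl]oxy}-3-methyl-6-[(triethylsilyl)oxy]hex-2-enal
Product: 27 (4S,5R)-4-[(1R,2Z,4S)-4-{[tert-butyl(dimethyl)silyl]oxy}-1-hydroxy-3-methyl-6-[(triethylsilyl)oxy]hex-2-en-1-yl]-5-[(1Z)-2-iodoprop-1-en-1-yl]-3-methylideneoxolan-2-one, via allylchromium species 26 (not isolated)
Conditions: CrCl2 (nickel-free, 3 equiv), THF, 0 °C → rt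
Reagents that add atoms: none
Why: Nozaki–Hiyama allylation in which the allylchromium adds through its ring γ-carbon via a chair transition state (ring substituent pseudo-equatorial, hence the anti C4/C1′ relationship) and on the face opposite the C5 alkenyl group (trans lactone), so the single centre of 13 sets both new centres; the alkenyl iodide is inert without nickel.

Step 20
Reactants: 27 (4S,5R)-4-[(1R,2Z,4S)-4-{[tert-butyl(dimethyl)silyl]oxy}-1-hydroxy-3-methyl-6-[(triethylsilyl)oxy]hex-2-en-1-yl]-5-[(1Z)-2-iodoprop-1-en-1-yl]-3-methylideneoxolan-2-one; 28 (2Z)-2-methylbut-2-enoic acid (angelic acid)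
Product: 30 (1R,2Z,4S)-4-{[tert-butyl(dimethyl)silyl]oxy}-1-[(2R,3S)-2-[(1Z)-2-iodoprop-1-en-1-yl]-4-methylidene-5-oxooxolan-3-yl]-3-methyl-6-[(triethylsilyl)oxy]hex-2-en-1-yl (2Z)-2-methylbut-2-enoate, via mixed anhydride 29 (not isolated)
Conditions: 28, 2,4,6-trichlorobenzoyl chloride, Et3N, toluene, rt; then 27, toluene, 70 °C (no DMAP)
Reagents that add atoms: none
Why: Yamaguchi esterification through the preformed mixed anhydride acylates the secondary alcohol with retention at carbon and, without DMAP, without angelate-to-tiglate isomerisation.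

Step 21
Reactants: 30 (1R,2Z,4S)-4-{[tert-butyl(dimethyl)silyl]oxy}-1-[(2R,3S)-2-[(1Z)-2-iodoprop-1-en-1-yl]-4-methylidene-5-oxooxolan-3-yl]-3-methyl-6-[(triethylsilyl)oxy]hex-2-en-1-yl (2Z)-2-methylbut-2-enoate
Product: 31 (1R,2Z,4S)-4-{[tert-butyl(dimethyl)silyl]oxy}-1-[(2R,3S)-2-[(1Z)-2-iodoprop-1-en-1-yl]-4-methylidene-5-oxooxolan-3-yl]-3-methyl-6-oxohex-2-en-1-yl (2Z)-2-methylbut-2-enoate
Conditions: (COCl)2, DMSO, CH2Cl2, −78 → −30 °C; then Et3N, −78 °C → rt
Reagents that add atoms: none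
Why: Under Swern conditions the primary triethylsilyl ether is cleaved and oxidised in one pot to the aldehyde, while the secondary TBS ether is untouched.

Step 22
Reactants: 31 (1R,2Z,4S)-4-{[tert-butyl(dimethyl)silyl]oxy}-1-[(2R,3S)-2-[(1Z)-2-iodoprop-1-en-1-yl]-4-methylidene-5-oxooxolan-3-yl]-3-methyl-6-oxohex-2-en-1-yl (2Z)-2-methylbut-2-enoate
Product: 33 (3aR,4R,5Z,7S,10Z,11aS)-7-{[tert-butyl(dimethyl)silyl]oxy}-9-hydroxy-6,10-dimethyl-3-methylidene-2-oxo-2,3,3a,4,7,8,9,11a-octahydrocyclodeca[b]furan-4-yl (2Z)-2-methylbut-2-enoate (both C9 epimers), via alkenylchromium species 32 (not isolated)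
Conditions: CrCl2 (10 equiv), NiCl2 (2 mol%), DMSO/THF, rt, 2 mM
Reagents that add atoms: none
Why: Nozaki–Hiyama–Kishi macrocyclisation, in which the (Z)-alkenyl iodide is activated by catalytic nickel and adds as the alkenylchromium to the aldehyde with retention of alkene geometry; the new carbinol centre is left uncontrolled because step 23 removes it.

Step 23
Reactants: 33 (3aR,4R,5Z,7S,10Z,11aS)-7-{[tert-butyl(dimethyl)silyl]oxy}-9-hydroxy-6,10-dimethyl-3-methylidene-2-oxo-2,3,3a,4,7,8,9,11a-octahydrocyclodeca[b]furan-4-yl (2Z)-2-methylbut-2-enoate (both C9 epimers)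
Product: 34 (3aS,4R,5Z,7S,10Z,11aS)-7-{[tert-butyl(dimethyl)silyl]oxy}-6,10-dimethyl-3-methylidene-2,9-dioxo-2,3,3a,4,7,8,9,11a-octahydrocyclodeca[b]furan-4-yl (2Z)-2-methylbut-2-enoate
Conditions: Dess–Martin periodinane, NaHCO3, CH2Cl2, 0 °C
Reagents that add atoms: none
Why: Dess–Martin oxidation converges both allylic alcohol epimers on one (Z)-enone (the 3a descriptor changes only through CIP priorities, not in space).

Step 24
Reactants: 34 (3aS,4R,5Z,7S,10Z,11aS)-7-{[tert-butyl(dimethyl)silyl]oxy}-6,10-dimethyl-3-methylidene-2,9-dioxo-2,3,3a,4,7,8,9,11a-octahydrocyclodeca[b]furan-4-yl (2Z)-2-methylbut-2-enoate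
Product: 35 (3aS,4R,5Z,7S,10Z,11aS)-7-hydroxy-6,10-dimethyl-3-methylidene-2,9-dioxo-2,3,3a,4,7,8,9,11a-octahydrocyclodeca[b]furan-4-yl (2Z)-2-methylbut-2-enoate
Conditions: HF·pyridine, pyridine, THF, 0 °C; used at once
Reagents that add atoms: none
Why: Buffered fluoride desilylation frees the C7 hydroxyl without touching the angelate or the methylene lactone.

Step 25
Reactants: 35 (3aS,4R,5Z,7S,10Z,11aS)-7-hydroxy-6,10-dimethyl-3-methylidene-2,9-dioxo-2,3,3a,4,7,8,9,11a-octahydrocyclodeca[b]furan-4-yl (2Z)-2-methylbut-2-enoate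
Product: 36 (3aR,4R,5Z,7S,9S,10Z,11aS)-7,9-dihydroxy-6,10-dimethyl-3-methylidene-2-oxo-2,3,3a,4,7,8,9,11a-octahydrocyclodeca[b]furan-4-yl (2Z)-2-methylbut-2-enoate (CNP0152559.1)
Conditions: Me4NBH(OAc)3, AcOH/MeCN (1:1), −30 °C
Reagents that add atoms: none
Why: Evans–Saksena reduction, in which the C7 hydroxyl binds the triacetoxyborohydride and delivers hydride intramolecularly through a chair transition state to give the 1,3-anti diol, i.e. (9S), leaving the methylene lactone and angelate alone.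

## Compound list

1 | acrolein | C=CC=O | starting material
2 | prop-1-ynylmagnesium bromide | CC#C[Mg]Br | starting material
3 | hex-1-en-4-yn-3-ol (racemic) | C=CC(O)C#CC | intermediate
4 | (3R)-hex-1-en-4-yn-3-ol | C=C[C@@H](O)C#CC | intermediate
5 | cyclic alkenylalanate of 4 (sodium salt, not isolated) | [Na+].C=C[C@H]1O[Al-](OCCOC)(OCCOC)C(C)=C1 | intermediate
6 | (3R,4Z)-5-iodohexa-1,4-dien-3-ol | C=C[C@@H](O)/C=C(/C)I | intermediate
7 | methyl 2-(hydroxymethyl)prop-2-enoate | C=C(CO)C(=O)OC | starting material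
8 | methyl 2-({[tert-butyl(dimethyl)silyl]oxy}methyl)prop-2-enoate | C=C(CO[Si](C)(C)C(C)(C)C)C(=O)OC | intermediate
9 | 2-({[tert-butyl(dimethyl)silyl]oxy}methyl)prop-2-enoic acid | C=C(CO[Si](C)(C)C(C)(C)C)C(=O)O | intermediate
10 | (3R,4Z)-5-iodohexa-1,4-dien-3-yl 2-({[tert-butyl(dimethyl)silyl]oxy}methyl)prop-2-enoate | C=C[C@@H](OC(=O)C(=C)CO[Si](C)(C)C(C)(C)C)/C=C(/C)I | intermediate
11 | (5R)-3-({[tert-butyl(dimethyl)silyl]oxy}methyl)-5-[(1Z)-2-iodoprop-1-en-1-yl]furan-2(5H)-one | O=C1O[C@@H](/C=C(/C)I)C=C1CO[Si](C)(C)C(C)(C)C | intermediate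
12 | (5R)-3-(hydroxymethyl)-5-[(1Z)-2-iodoprop-1-en-1-yl]furan-2(5H)-one | O=C1O[C@@H](/C=C(/C)I)C=C1CO | intermediate
13 | (5R)-3-(bromomethyl)-5-[(1Z)-2-iodoprop-1-en-1-yl]furan-2(5H)-one | O=C1O[C@@H](/C=C(/C)I)C=C1CBr | intermediate
14 | propane-1,3-diol | OCCCO | starting material
15 | 3-[(triethylsilyl)oxy]propan-1-ol | CC[Si](CC)(CC)OCCCO | intermediate
16 | 3-[(triethylsilyl)oxy]propanal | CC[Si](CC)(CC)OCCC=O | intermediate
17 | methyl prop-2-ynoate | C#CC(=O)OC | starting material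
18 | methyl 3-lithioprop-2-ynoate (not isolated) | [Li]C#CC(=O)OC | intermediate
19 | methyl 4-hydroxy-6-[(triethylsilyl)oxy]hex-2-ynoate (racemic) | CC[Si](CC)(CC)OCCC(O)C#CC(=O)OC | intermediate
20 | methyl 4-oxo-6-[(triethylsilyl)oxy]hex-2-ynoate | CC[Si](CC)(CC)OCCC(=O)C#CC(=O)OC | intermediate
21 | methyl (4S)-4-hydroxy-6-[(triethylsilyl)oxy]hex-2-ynoate | CC[Si](CC)(CC)OCC[C@H](O)C#CC(=O)OC | intermediate
22 | methyl (4S)-4-{[tert-butyl(dimethyl)silyl]oxy}-6-[(triethylsilyl)oxy]hex-2-ynoate | CC[Si](CC)(CC)OCC[C@H](O[Si](C)(C)C(C)(C)C)C#CC(=O)OC | intermediate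
23 | methyl (2Z,4S)-4-{[tert-butyl(dimethyl)silyl]oxy}-3-methyl-6-[(triethylsilyl)oxy]hex-2-enoate | CC[Si](CC)(CC)OCC[C@H](O[Si](C)(C)C(C)(C)C)/C(C)=C\C(=O)OC | intermediate
24 | (2Z,4S)-4-{[tert-butyl(dimethyl)silyl]oxy}-3-methyl-6-[(triethylsilyl)oxy]hex-2-en-1-ol | CC[Si](CC)(CC)OCC[C@H](O[Si](C)(C)C(C)(C)C)/C(C)=C\CO | intermediate
25 | (2Z,4S)-4-{[tert-butyl(dimethyl)silyl]oxy}-3-methyl-6-[(triethylsilyl)oxy]hex-2-enal | CC[Si](CC)(CC)OCC[C@H](O[Si](C)(C)C(C)(C)C)/C(C)=C\C=O | intermediate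
26 | {[(5R)-5-[(1Z)-2-iodoprop-1-en-1-yl]-2-oxo-2,5-dihydrofuran-3-yl]methyl}chromium dichloride (not isolated) | O=C1O[C@@H](/C=C(/C)I)C=C1C[Cr](Cl)Cl | intermediate
27 | (4S,5R)-4-[(1R,2Z,4S)-4-{[tert-butyl(dimethyl)silyl]oxy}-1-hydroxy-3-methyl-6-[(triethylsilyl)oxy]hex-2-en-1-yl]-5-[(1Z)-2-iodoprop-1-en-1-yl]-3-methylideneoxolan-2-one | C=C1C(=O)O[C@@H](/C=C(/C)I)[C@@H]1[C@H](O)/C=C(/C)[C@H](CCO[Si](CC)(CC)CC)O[Si](C)(C)C(C)(C)C | intermediate
28 | (2Z)-2-methylbut-2-enoic acid (angelic acid) | C/C=C(/C)C(=O)O | starting material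
29 | (2Z)-2-methylbut-2-enoic 2,4,6-trichlorobenzoic anhydride (not isolated) | C/C=C(/C)C(=O)OC(=O)c1c(Cl)cc(Cl)cc1Cl | intermediate
30 | (1R,2Z,4S)-4-{[tert-butyl(dimethyl)silyl]oxy}-1-[(2R,3S)-2-[(1Z)-2-iodoprop-1-en-1-yl]-4-methylidene-5-oxooxolan-3-yl]-3-methyl-6-[(triethylsilyl)oxy]hex-2-en-1-yl (2Z)-2-methylbut-2-enoate | C=C1C(=O)O[C@@H](/C=C(/C)I)[C@@H]1[C@H](OC(=O)/C(C)=C\C)/C=C(/C)[C@H](CCO[Si](CC)(CC)CC)O[Si](C)(C)C(C)(C)C | intermediate
31 | (1R,2Z,4S)-4-{[tert-butyl(dimethyl)silyl]oxy}-1-[(2R,3S)-2-[(1Z)-2-iodoprop-1-en-1-yl]-4-methylidene-5-oxooxolan-3-yl]-3-methyl-6-oxohex-2-en-1-yl (2Z)-2-methylbut-2-enoate | C=C1C(=O)O[C@@H](/C=C(/C)I)[C@@H]1[C@H](OC(=O)/C(C)=C\C)/C=C(/C)[C@H](CC=O)O[Si](C)(C)C(C)(C)C | intermediate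
32 | alkenylchromium dichloride from 31, CrCl2 in place of iodine (not isolated) | C=C1C(=O)O[C@@H](/C=C(/C)[Cr](Cl)Cl)[C@@H]1[C@H](OC(=O)/C(C)=C\C)/C=C(/C)[C@H](CC=O)O[Si](C)(C)C(C)(C)C | intermediate
33 | (3aR,4R,5Z,7S,10Z,11aS)-7-{[tert-butyl(dimethyl)silyl]oxy}-9-hydroxy-6,10-dimethyl-3-methylidene-2-oxo-2,3,3a,4,7,8,9,11a-octahydrocyclodeca[b]furan-4-yl (2Z)-2-methylbut-2-enoate (both C9 epimers) | C=C1C(=O)O[C@H]2/C=C(/C)C(O)C[C@H](O[Si](C)(C)C(C)(C)C)/C(C)=C\[C@@H](OC(=O)/C(C)=C\C)[C@H]12 | intermediate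
34 | (3aS,4R,5Z,7S,10Z,11aS)-7-{[tert-butyl(dimethyl)silyl]oxy}-6,10-dimethyl-3-methylidene-2,9-dioxo-2,3,3a,4,7,8,9,11a-octahydrocyclodeca[b]furan-4-yl (2Z)-2-methylbut-2-enoate | C=C1C(=O)O[C@H]2/C=C(/C)C(=O)C[C@H](O[Si](C)(C)C(C)(C)C)/C(C)=C\[C@@H](OC(=O)/C(C)=C\C)[C@H]12 | intermediate
35 | (3aS,4R,5Z,7S,10Z,11aS)-7-hydroxy-6,10-dimethyl-3-methylidene-2,9-dioxo-2,3,3a,4,7,8,9,11a-octahydrocyclodeca[b]furan-4-yl (2Z)-2-methylbut-2-enoate | C=C1C(=O)O[C@H]2/C=C(/C)C(=O)C[C@H](O)/C(C)=C\[C@@H](OC(=O)/C(C)=C\C)[C@H]12 | intermediate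
36 | (3aR,4R,5Z,7S,9S,10Z,11aS)-7,9-dihydroxy-6,10-dimethyl-3-methylidene-2-oxo-2,3,3a,4,7,8,9,11a-octahydrocyclodeca[b]furan-4-yl (2Z)-2-methylbut-2-enoate (CNP0152559.1) | C=C1C(=O)O[C@H]2/C=C(/C)[C@@H](O)C[C@H](O)/C(C)=C\[C@@H](OC(=O)/C(C)=C\C)[C@H]12 | target

## Step count and risk

Total steps: 25. Fragment A takes steps 1–3 and 6–9 (7 steps) plus steps 4–5 for acid 9; fragment B takes steps 10–18 (9 steps); coupling and endgame take steps 19–25 (7 steps).
Longest linear sequence: 16 steps (10–18, then 19–25).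

The three steps most likely to fail:

**Step 19 (chromium allylation).** The C1′ configuration rests on a chair transition state, and a sizeable amount of the C1′ epimer would spoil the C4 centre of the target. The fallback sets out from 13 and 25 and comes back to the route at 30. If the allylation gives the C1′ epimer, (4S,5R)-4-[(1S,2Z,4S)-4-{[tert-butyl(dimethyl)silyl]oxy}-1-hydroxy-3-methyl-6-[(triethylsilyl)oxy]hex-2-en-1-yl]-5-[(1Z)-2-iodoprop-1-en-1-yl]-3-methylideneoxolan-2-one F1, as the main or a substantial product, it is separated and esterified with angelic acid 28 under Mitsunobu conditions (PPh3, DIAD, toluene, 0 °C). This inverts C1′ and gives 30 directly, so the centre is then set by SN2 displacement and not by the allylation transition state.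

**Step 22 (NHK macrocyclisation).** The ring is strained, and the exocyclic methylene of the lactone lies within reach of the alkenyl–nickel carbon, so carbometallation or reduction of the acrylate could compete. The fallback sets out from 30 and comes back at 34, and masks the acrylate before ring closure. Compound 30 is treated with Me2NH in THF at 0 °C to give the conjugate adduct, the 3-[(dimethylamino)methyl] lactone F2. Swern conditions as in step 21 give the aldehyde F3, and the CrCl2/NiCl2 cyclisation then gives the macrocyclic amino alcohol F4. Dess–Martin oxidation gives the amino enone F5, MeI in MeCN gives the methiodide F6, and aqueous NaHCO3 eliminates trimethylamine to restore the methylene group, giving 34.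

**Step 25 (directed anti reduction).** In the macrocycle the chair-like internal hydride delivery may be distorted, and the (Z)-enone could suffer oxa-Michael addition by the C7 hydroxyl before it is reduced. The fallback sets out from 34 and comes back at 36, and sets C9 by reagent control before the hydroxyl is freed. Compound 34 is reduced with (R)-2-methyl-CBS-oxazaborolidine and catecholborane in toluene at −78 °C, where the alkenyl group acts as the large substituent, to give the (9S)-alcohol F7. HF·pyridine in THF then removes the silyl group to give 36.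

## Further compounds

F1 | step 19 | (4S,5R)-4-[(1S,2Z,4S)-4-{[tert-butyl(dimethyl)silyl]oxy}-1-hydroxy-3-methyl-6-[(triethylsilyl)oxy]hex-2-en-1-yl]-5-[(1Z)-2-iodoprop-1-en-1-yl]-3-methylideneoxolan-2-one | C=C1C(=O)O[C@@H](/C=C(/C)I)[C@@H]1[C@@H](O)/C=C(/C)[C@H](CCO[Si](CC)(CC)CC)O[Si](C)(C)C(C)(C)C
F2 | step 22 | dimethylamine adduct of 30, 3-[(dimethylamino)methyl] lactone (C3 epimers) | CN(C)CC1C(=O)O[C@@H](/C=C(/C)I)[C@@H]1[C@H](OC(=O)/C(C)=C\C)/C=C(/C)[C@H](CCO[Si](CC)(CC)CC)O[Si](C)(C)C(C)(C)C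
F3 | step 22 | aldehyde from F2, 6-oxo in place of the triethylsilyloxy group | CN(C)CC1C(=O)O[C@@H](/C=C(/C)I)[C@@H]1[C@H](OC(=O)/C(C)=C\C)/C=C(/C)[C@H](CC=O)O[Si](C)(C)C(C)(C)C
F4 | step 22 | macrocyclic amino alcohol, 3-[(dimethylamino)methyl] analogue of 33 (C3 and C9 epimers) | CN(C)CC1C(=O)O[C@H]2/C=C(/C)C(O)C[C@H](O[Si](C)(C)C(C)(C)C)/C(C)=C\[C@@H](OC(=O)/C(C)=C\C)[C@H]12
F5 | step 22 | macrocyclic amino enone, 3-[(dimethylamino)methyl] analogue of 34 | CN(C)CC1C(=O)O[C@H]2/C=C(/C)C(=O)C[C@H](O[Si](C)(C)C(C)(C)C)/C(C)=C\[C@@H](OC(=O)/C(C)=C\C)[C@H]12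
F6 | step 22 | methiodide of F5, trimethylammonium iodide | C[N+](C)(C)CC1C(=O)O[C@H]2/C=C(/C)C(=O)C[C@H](O[Si](C)(C)C(C)(C)C)/C(C)=C\[C@@H](OC(=O)/C(C)=C\C)[C@H]12.[I-]
F7 | step 25 | (3aR,4R,5Z,7S,9S,10Z,11aS)-7-{[tert-butyl(dimethyl)silyl]oxy}-9-hydroxy-6,10-dimethyl-3-methylidene-2-oxo-2,3,3a,4,7,8,9,11a-octahydrocyclodeca[b]furan-4-yl (2Z)-2-methylbut-2-enoate | C=C1C(=O)O[C@H]2/C=C(/C)[C@@H](O)C[C@H](O[Si](C)(C)C(C)(C)C)/C(C)=C\[C@@H](OC(=O)/C(C)=C\C)[C@H]12
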